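**Retrosynthetic overview**
1. The aryl ether is made last: C11–O by Mitsunobu coupling of diol 16 with umbelliferone.
2. C-9 and C-3 are set on keto dienoate 12: deconjugative α-protonation (C-9 H, 8(12)-methylidene, 6-ene retained), then equatorial hydride delivery (axial C-3 OH).
3. Ring A is closed last by the key C3–C4 bond: an aldehyde-derived Breslow intermediate (acyl anion equivalent) adds to the isopropenyl group, giving the ketone and the gem-dimethyl carbon in one step.
4. C-11 comes from carbonylation of a dienyl triflate of the ring B enone; the quaternary C-10 comes from two successive α'-alkylations (methyl, then a masked 3-oxopropyl chain) anti to isopropenyl.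
5. Ring B and C-5 come from (S)-carvone; ring order is B (chiral pool), then A.

Assumption: the SMILES defines the target as the (3S,5S,9R,10R) isomer. Drimane-type locants are used in the Why lines: C-3 carbinol, C-4 gem-dimethyl, C-5/C-10 ring fusion, C-9 bearing C-11 (CH2O), C-8 bearing the methylidene C-12.

**Step 1**
Reactants: 1 (S)-(+)-carvone
Product: 3 (5S)-2,6-dimethyl-5-(prop-1-en-2-yl)cyclohex-2-en-1-one (6-methylcarvone, mixture of C-6 epimers), via lithium enolate 2 (not isolated)
Conditions: LiN(i-Pr)2, THF, −78 °C; MeI, −78 → 0 °C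
Reagents that add atoms: methyl iodide, CI
Why: Kinetic deprotonation at the α' carbon gives the cross-conjugated lithium enolate, which is C-methylated (enolate alkylation); the new C-6 centre is re-enolised in step 2 and the carvone stereocentre is untouched.

**Step 2**
Reactants: 3 6-methylcarvone; 4 2-(2-bromoethyl)-1,3-dioxolane
Product: 6 (5R,6R)-6-[2-(1,3-dioxolan-2-yl)ethyl]-2,6-dimethyl-5-(prop-1-en-2-yl)cyclohex-2-en-1-one, via lithium enolate 5 (not isolated)
Conditions: LiN(i-Pr)2, THF, −78 → −20 °C; 4, n-Bu4NI (cat.), DMPU, −78 °C → rt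
Reagents that add atoms: none
Why: Enolate alkylation (SN2, iodide formed in situ) of the tetrasubstituted α' enolate occurs anti to the neighbouring isopropenyl group, so the chain is trans and the methyl cis to isopropenyl; this fixes the quaternary centre (future C-10) and hence the later trans ring fusion.

**Step 3**
Reactants: 6 acetal enone
Product: 8 (5R,6R)-6-[2-(1,3-dioxolan-2-yl)ethyl]-2,6-dimethyl-5-(prop-1-en-2-yl)cyclohexa-1,3-dien-1-yl trifluoromethanesulfonate, via potassium dienolate 7 (not isolated)
Conditions: KN(SiMe3)2, THF, −78 °C; PhNTf2, −78 → 0 °C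
Reagents that add atoms: N-phenylbis(trifluoromethanesulfonimide), O=S(=O)(N(c1ccccc1)S(=O)(=O)C(F)(F)F)C(F)(F)F
Why: With the α' carbon quaternary, the only acidic site is the γ-CH2, so the linear dienolate forms and is O-triflated (enol triflate formation) without touching a stereocentre.

**Step 4**
Reactants: 8 dienyl triflate
Product: 9 methyl (5R,6R)-6-[2-(1,3-dioxolan-2-yl)ethyl]-2,6-dimethyl-5-(prop-1-en-2-yl)cyclohexa-1,3-diene-1-carboxylate
Conditions: Pd(OAc)2 (5 mol%), PPh3 (10 mol%), CO (1 atm), MeOH, Et3N, DMF, 60 °C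
Reagents that add atoms: carbon monoxide, [C-]#[O+]; methanol, CO
Why: Palladium-catalysed alkoxycarbonylation of the alkenyl triflate (oxidative addition, CO insertion, methanolysis) installs C-11 at the ester level; the acetal and isopropenyl group are inert.

**Step 5**
Reactants: 9 acetal dienoate
Product: 10 methyl (5R,6R)-2,6-dimethyl-6-(3-oxopropyl)-5-(prop-1-en-2-yl)cyclohexa-1,3-diene-1-carboxylate
Conditions: 1 M HCl, THF, rt
Reagents that add atoms: water, O
Why: Acid-catalysed acetal hydrolysis unmasks the aldehyde; the conjugated dienoate and the isopropenyl group tolerate dilute acid at room temperature.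

**Step 6 (key step)**
Reactants: 10 aldehyde dienoate
Product: 12 methyl (4aS,8aR)-2,5,5,8a-tetramethyl-6-oxo-4a,5,6,7,8,8a-hexahydronaphthalene-1-carboxylate (trans-fused), via Breslow enaminol 11 (not isolated)
Conditions: 4,5-dimethyl-3-(2,4,6-trimethylphenyl)thiazol-3-ium perchlorate (20 mol%), 1,8-diazabicyclo[5.4.0]undec-7-ene (DBU, 20 mol%), 1,4-dioxane (0.05 M), 120 °C, sealed tube
Reagents that add atoms: none
Why: Proposed new method: the thiazol-2-ylidene turns the aliphatic aldehyde into a Breslow enaminol (acyl anion equivalent) whose nucleophilic C-3 bonds to the internal carbon of the unactivated isopropenyl alkene while the enol O–H is delivered to the CH2 terminus in a concerted Conia-ene-like, six-membered-ring-forming transition state, giving the C-3 ketone and the gem-dimethyl C-4 at once; the closest known reaction type is the NHC-catalysed intramolecular hydroacylation of unactivated olefins (aryl aldehydes with allyl ethers, including 1,1-disubstituted alkenes that give quaternary carbons); no new stereocentre forms and the trans fusion follows from the trans chain/isopropenyl arrangement set in step 2.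

**Step 7**
Reactants: 12 keto dienoate
Product: 14 methyl (1R,4aS,8aR)-5,5,8a-trimethyl-2-methylidene-6-oxo-1,2,4a,5,6,7,8,8a-octahydronaphthalene-1-carboxylate, via dilithium bis-enolate 13 (not isolated)
Conditions: LiN(i-Pr)2 (2.5 equiv), THF/DMPU, −78 °C; AcOH, −78 °C
Reagents that add atoms: none
Why: Deconjugative kinetic protonation: the base removes a proton from the γ-methyl cis to the ester (and enolises the ketone, which simply returns on quench), and α-protonation of the extended enolate from the face opposite the angular methyl gives the 8(12)-methylidene and the C-9 hydrogen trans to that methyl (ester equatorial).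

**Step 8**
Reactants: 14 keto ester
Product: 16 (2S,4aR,5R,8aS)-5-(hydroxymethyl)-1,1,4a-trimethyl-6-methylidene-1,2,3,4,4a,5,6,8a-octahydronaphthalen-2-ol, via lithium alkoxide 15 (not isolated)
Conditions: LiBH(s-Bu)3 (1.2 equiv), THF, −78 °C; then LiAlH4, −78 → 0 °C; H2O/aq NaOH work-up
Reagents that add atoms: none
Why: The bulky borohydride attacks the 4,4-dimethyl-3-ketone along the equatorial trajectory to give the axial C-3 alcohol (trans to the angular methyl), and LiAlH4 then reduces the non-conjugated ester to the primary alcohol (hydride reductions).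

**Step 9**
Reactants: 16 diol; 17 umbelliferone (7-hydroxy-2H-chromen-2-one)
Product: 18 7-{[(1R,4aS,6S,8aR)-6-hydroxy-5,5,8a-trimethyl-2-methylidene-1,2,4a,5,6,7,8,8a-octahydronaphthalen-1-yl]methoxy}-2H-chromen-2-one (target)
Conditions: PPh3, DIAD, THF, 0 °C → rt
Reagents that add atoms: none
Why: Mitsunobu etherification alkylates the acidic phenol with the activated primary alcohol without touching a stereocentre, while the axial secondary alcohol next to the gem-dimethyl carbon is too hindered to react.

**Compound list**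
1 | (S)-(+)-carvone | CC1=CC[C@@H](CC1=O)C(C)=C | starting material
2 | lithium cross-conjugated enolate of 1 | CC1=CC[C@H](C(C)=C)C=C1[O-].[Li+] | intermediate
3 | (5S)-2,6-dimethyl-5-(prop-1-en-2-yl)cyclohex-2-en-1-one, C-6 epimer mixture | CC1=CC[C@H](C(C)=C)C(C)C1=O | intermediate
4 | 2-(2-bromoethyl)-1,3-dioxolane | BrCCC1OCCO1 | starting material
5 | lithium enolate of 3 | CC1=CC[C@H](C(C)=C)C(C)=C1[O-].[Li+] | intermediate
6 | (5R,6R)-6-[2-(1,3-dioxolan-2-yl)ethyl]-2,6-dimethyl-5-(prop-1-en-2-yl)cyclohex-2-en-1-one | CC1=CC[C@H](C(C)=C)[C@@](C)(CCC2OCCO2)C1=O | intermediate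
7 | potassium dienolate of 6 | CC=1C=C[C@H](C(C)=C)[C@@](C)(CCC2OCCO2)C=1[O-].[K+] | intermediate
8 | (5R,6R)-6-[2-(1,3-dioxolan-2-yl)ethyl]-2,6-dimethyl-5-(prop-1-en-2-yl)cyclohexa-1,3-dien-1-yl trifluoromethanesulfonate | CC=1C=C[C@H](C(C)=C)[C@@](C)(CCC2OCCO2)C=1OS(=O)(=O)C(F)(F)F | intermediate
9 | methyl (5R,6R)-6-[2-(1,3-dioxolan-2-yl)ethyl]-2,6-dimethyl-5-(prop-1-en-2-yl)cyclohexa-1,3-diene-1-carboxylate | CC=1C=C[C@H](C(C)=C)[C@@](C)(CCC2OCCO2)C=1C(=O)OC | intermediate
10 | methyl (5R,6R)-2,6-dimethyl-6-(3-oxopropyl)-5-(prop-1-en-2-yl)cyclohexa-1,3-diene-1-carboxylate | CC=1C=C[C@H](C(C)=C)[C@@](C)(CCC=O)C=1C(=O)OC | intermediate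
11 | Breslow enaminol of 10 (aldehyde carbon bonded to C-2 of the N-mesityl-4,5-dimethylthiazoline) | CC=1C=C[C@H](C(C)=C)[C@@](C)(CCC(O)=C2SC(C)=C(C)N2c2c(C)cc(C)cc2C)C=1C(=O)OC | intermediate
12 | methyl (4aS,8aR)-2,5,5,8a-tetramethyl-6-oxo-4a,5,6,7,8,8a-hexahydronaphthalene-1-carboxylate | CC=1C=C[C@@H]2C(C)(C)C(=O)CC[C@@]2(C)C=1C(=O)OC | intermediate
13 | dilithium bis-enolate of 12 (ketone enolate plus extended ester enolate) | C=C1C=C[C@@H]2C(C)(C)C([O-])=CC[C@@]2(C)C1=C([O-])OC.[Li+].[Li+] | intermediate
14 | methyl (1R,4aS,8aR)-5,5,8a-trimethyl-2-methylidene-6-oxo-1,2,4a,5,6,7,8,8a-octahydronaphthalene-1-carboxylate | C=C1C=C[C@@H]2C(C)(C)C(=O)CC[C@@]2(C)[C@@H]1C(=O)OC | intermediate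
15 | lithium alkoxide of methyl (1R,4aS,6S,8aR)-6-hydroxy-5,5,8a-trimethyl-2-methylidene-1,2,4a,5,6,7,8,8a-octahydronaphthalene-1-carboxylate | C=C1C=C[C@@H]2C(C)(C)[C@@H]([O-])CC[C@@]2(C)[C@@H]1C(=O)OC.[Li+] | intermediate
16 | (2S,4aR,5R,8aS)-5-(hydroxymethyl)-1,1,4a-trimethyl-6-methylidene-1,2,3,4,4a,5,6,8a-octahydronaphthalen-2-ol | C=C1C=C[C@@H]2C(C)(C)[C@@H](O)CC[C@@]2(C)[C@@H]1CO | intermediate
17 | umbelliferone (7-hydroxy-2H-chromen-2-one) | Oc1ccc2ccc(=O)oc2c1 | starting material
18 | 7-{[(1R,4aS,6S,8aR)-6-hydroxy-5,5,8a-trimethyl-2-methylidene-1,2,4a,5,6,7,8,8a-octahydronaphthalen-1-yl]methoxy}-2H-chromen-2-one | C=C1C=C[C@@H]2C(C)(C)[C@@H](O)CC[C@@]2(C)[C@@H]1COc1ccc2ccc(=O)oc2c1 | target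

**Totals**
Total step count: 9. Longest linear sequence: 9 steps, from (S)-carvone 1 to 18.

**Three steps most likely to fail**

Step 6 (hydroacylation of an unactivated alkene by an aliphatic Breslow intermediate). The risks are aldol or benzoin side reactions of the enolisable aldehyde, a competing vinylogous Stetter addition to the δ-carbon of the dienoate, and base-mediated epimerisation at C-5. The fallback replaces the acyl anion by a nucleophilic tertiary radical attacking an electrophilic nitrile. It sets out from aldehyde 10, which is converted (H2NOH·HCl, pyridine; then (CF3CO)2O) into methyl (5R,6R)-6-(2-cyanoethyl)-2,6-dimethyl-5-(prop-1-en-2-yl)cyclohexa-1,3-diene-1-carboxylate F3. Hydrogen-atom transfer to the isopropenyl group (Fe(acac)3, PhSiH3, EtOH, 60 °C) gives the tertiary C-4 radical, which cyclises 6-exo onto the nitrile carbon. Acidic work-up (1 M HCl) hydrolyses the resulting imine to ketone 12, where the route is rejoined.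

Step 2 (quaternary centre from an unactivated, elimination-prone alkyl halide). The fallback sets out from 3 and uses a reactive allylic electrophile followed by oxidation. Allylation (LiN(i-Pr)2; allyl bromide) gives (5R,6R)-6-allyl-2,6-dimethyl-5-(prop-1-en-2-yl)cyclohex-2-en-1-one F1. Aldehyde-selective Wacker oxidation of the monosubstituted alkene (PdCl2(PhCN)2, CuCl2, AgNO2, O2, t-BuOH/MeNO2) gives (5R,6R)-2,6-dimethyl-6-(3-oxopropyl)-5-(prop-1-en-2-yl)cyclohex-2-en-1-one F2. Chemoselective acetalisation of the aldehyde (ethylene glycol, pyridinium p-toluenesulfonate, benzene, reflux) rejoins the route at 6.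

Step 7 (regio- and face-selectivity of the kinetic protonation, with a ketone enolate present). The fallback is photochemical deconjugation, setting out from 12: irradiation at 254 nm with catalytic 1,2-dimethylimidazole causes a 1,5-hydrogen shift from the cis γ-methyl to the ester carbonyl. The photodienol then ketonises by α-protonation from the face away from the angular methyl. This leads straight to 14, where the route is rejoined, and makes no new compound F0.

**Further compounds**
F1 | step 2 | (5R,6R)-6-allyl-2,6-dimethyl-5-(prop-1-en-2-yl)cyclohex-2-en-1-one | CC1=CC[C@H](C(C)=C)[C@@](C)(CC=C)C1=O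
F2 | step 2 | (5R,6R)-2,6-dimethyl-6-(3-oxopropyl)-5-(prop-1-en-2-yl)cyclohex-2-en-1-one | CC1=CC[C@H](C(C)=C)[C@@](C)(CCC=O)C1=O
F3 | step 6 | methyl (5R,6R)-6-(2-cyanoethyl)-2,6-dimethyl-5-(prop-1-en-2-yl)cyclohexa-1,3-diene-1-carboxylate | CC=1C=C[C@H](C(C)=C)[C@@](C)(CCC#N)C=1C(=O)OC
F0 | step 7 | none | none
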